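All runs are calculated on assumed constants; the scatter is artificial.

Start from what is left. The flask, called epsilon while it runs, has been followed to 40.0 h, and the question is where target stands at 3.0 d and whether a remedy adds to it.

| flask | starting material | reagent | free catalyst | temperature | remark | time |
|---|---|---|---|---|---|---|
| epsilon | 0.33 M | 2.5 equiv | 2 mol% | 25 °C | the very flask that is asked about, followed so far |  |
| delta | 0.33 M | 1.2 equiv | 2 mol% | 10 °C | run made earlier |  |
| flask | 0.33 M | 2.50 equiv | 2 mol% | 25 °C |  | 3.0 d |

| run | time / h | target / % | starting material / % |
|---|---|---|---|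
| epsilon | 3.00 | 10.8 | 85.1 |
| epsilon | 8.00 | 20.3 | 66.7 |
| epsilon | 20.0 | 22.8 | 34.0 |
| epsilon | 40.0 | 21.7 | 10.3 |
| delta | 1.00 | 1.1 | 97.3 |
| delta | 2.00 | 2.3 | 97.4 |
| delta | 5.00 | 3.8 | 94.9 |
| delta | 12.0 | 8.1 | 89.5 |

(each reading ± 0.5 percentage points)

- target, in percent of the starting material first charged, at 3.0 d
- the remedy with the largest gain of target, or "none" below 2 percentage points (south-west / south / north / north-west / none)
- target present, in percent of the starting material first charged, after north
- target present, in percent of the starting material first charged, after north-west

- south-west: change nothing and wait 3.0 d more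
- south: at 3.0 d raise the temperature by 20 K, then wait 3.0 d
- north: at 3.0 d take out 90% of the released group then present, then wait 3.0 d
- north-west: at 3.0 d add free catalyst, 50.0% of the amount charged, then wait 3.0 d

- additions bring no volume worth counting

In the epsilon run, starting material falls from 34.0% at 20.0 h to 10.3% at 40.0 h. Read as first-order decay, this gives a constant of 0.0597 h⁻¹, so about 1.52% remains at 3.0 d. At the last reading, 24.2% of the reacted material is target, which suggests 23.8% at 3.0 d.

The objection is that this share is moving: it read 34.5% at 20.0 h. Suppose instead that target's excess over its final level shrinks in step with the fraction left. Target is then a straight line against the fraction left, with slope 0.0464. Where that line reaches zero left stands the resting share, the target in percent of the charge once no starting material remains: 21.2%, uncertain by 0.75 percentage points from the scatter.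

A second objection is that the line gives 24.3% at 8.00 h, higher than the reading of 20.3%, so it fails early. It is therefore used over the last stretch, where the extrapolation is short, and gives 21.3% at 3.0 d. Waiting then moves target by 0.071 points, less than the 2 points that counts. The share is read at one temperature, and the delta run differs in reagent as well, so this reckoning leaves heating open.

The forecast gives 21.5%, best none, 11% after north and 21.5% after north-west, and says of temperature: “Heating shifts it little”.

The flask gives 19.9%, and 19.6% after north and 19.6% after north-west. The best remedy is south, with a gain of 36 points, against none in the forecast, and flask and forecast part a second time on north, where the flask gives 19.6% and the forecast 11%.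

    starting material + free catalyst ⇌ catalyst intermediate A (K = 3.30 M⁻¹, k = 0.160 M⁻¹ s⁻¹, Ea = 41.0 kJ mol⁻¹, ΔH = −73.0 kJ mol⁻¹)
    reagent + catalyst intermediate A ⇌ catalyst intermediate B (K = 0.840 M⁻¹, k = 0.00220 M⁻¹ s⁻¹, Ea = 68.0 kJ mol⁻¹, ΔH = 19.0 kJ mol⁻¹)
    catalyst intermediate B → released group + catalyst intermediate C (k = 0.0120 s⁻¹, Ea = 87.0 kJ mol⁻¹)
    catalyst intermediate C ⇌ free catalyst + target (K = 0.980 M, k = 0.210 s⁻¹, Ea = 82.0 kJ mol⁻¹, ΔH = −66.0 kJ mol⁻¹)
    target ⇌ isomer of the product (K = 4.10, k = 4.20 × 10⁻⁵ s⁻¹, Ea = 93.0 kJ mol⁻¹, ΔH = −66.0 kJ mol⁻¹)
    (constants at 25 °C)

At 7.20 h the flask held 68.0% starting material, 19.3% target and 11.8% isomer of the product, with catalyst intermediate A at 38.6% of the catalyst. By 72.0 h it held 1.42%, 19.9% and 78.5%, the exchange of target and isomer of the product having a relaxation half-life, by that step alone and both ways together, short against that time, which is thermodynamic control. The resting share, taken on the 98.6% reacted, gives 20.9% here. It also means isomer of the product over target of 3.71. Shifted with the heat of the last step, that ratio gives 48.0% target for the same flask at 40 °C, and the computed flask gives 45.3%.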